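**Retrosynthetic overview**

1. The target is the 2,6-diangelate of a dauc-8-ene-2α,4β,6α-triol. The esters go on last, and both secondary carbinols are set in one hydroxyl-directed reduction of a 2,6-diketone whose carbonyls are both β to the C4 tertiary alcohol.
2. The seven-membered ring is closed late by ring-closing metathesis (C8=C9) between an allyl group on C1 and a methallyl ketone on C5 of a fully substituted cyclopentane.
3. That cyclopentane (C1–C5) is made in one operation on a chiral 4-allyl-5-menthyloxybutenolide: decarboxylative radical conjugate addition forms C1–C2, and the lactone enolate released by radical–polar crossover closes C5–C4 by aldol addition to an isopropyl ketone (formal (3+2) annulation).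
4. Enabling feature: in the five-membered ring, the C4 carbinol is β to the C6 oxygen function through C5 (aldol retron), quaternary C1 is the β-carbon of that same C6 carbonyl (conjugate-addition retron), and the C1 methyl carbon (C15) is cis to C6. C15–O–C6(=O) can therefore be held as a γ-lactone, whose obligatory cis fusion becomes the trans 5–7 junction once the lactone is opened and C15–O is reduced to CH3; annulation directly on a cycloheptenone would give the cis-fused skeleton.
5. Ring order: butenolide (temporary ring) → cyclopentane (key step) → lactone opened and C15 deoxygenated → cycloheptene by metathesis.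

Key step: step 5

Remark: carotane (daucane) numbering is used throughout: five-membered ring C1 (quaternary, methyl C15)–C2–C3–C4 (OH, isopropyl)–C5, seven-membered ring C1–C5–C6–C7–C8(methyl)=C9–C10, and β is the face of the C1 methyl. Step 5 is assumed to give both C2 epimers, which are carried together until C2 is oxidised (step 13) and re-set (step 14).

**Route**

Step 1
Reactants: 1 pent-4-enal; 2 glyoxylic acid monohydrate
Product: 3 5-hydroxy-4-(prop-2-en-1-yl)furan-2(5H)-one (racemic lactol)
Conditions: morpholine hydrochloride, dioxane–H2O, reflux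
Reagents that add atoms: none
Why: Amine-mediated aldol condensation of the aldehyde α-carbon with glyoxylic acid and lactol closure of the resulting (Z)-4-oxobut-2-enoic acid is the standard entry to 4-alkyl-5-hydroxybutenolides, and the lactol carbon needs no control because it equilibrates.

Step 2
Reactants: 3 5-hydroxy-4-(prop-2-en-1-yl)furan-2(5H)-one; 4 (1R,2S,5R)-(−)-menthol
Product: 5 (5R)-5-[(1R,2S,5R)-menthyloxy]-4-(prop-2-en-1-yl)furan-2(5H)-one
Conditions: cat. p-TsOH, toluene, reflux (Dean–Stark); crystallisation of the (5R) acetal, mother liquor re-equilibrated with acid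
Reagents that add atoms: none
Why: Acid-catalysed acetalisation of the lactol is reversible at the acetal carbon, so crystallisation with re-equilibration should converge on the (5R) acetal, whose alkoxy group later shields one face of the butenolide.

Step 3
Reactants: 6 3-methylbutan-2-one; 2 glyoxylic acid monohydrate
Product: 7 2-hydroxy-5-methyl-4-oxohexanoic acid (racemic)
Conditions: pyrrolidine (20 mol %), excess 6 as solvent, rt
Reagents that add atoms: none
Why: Enamine-mediated direct aldol addition at the methyl group of the ketone to the aldehyde of glyoxylic acid should give the γ-keto α-hydroxy acid, whose stereocenter is irrelevant because it becomes a planar radical in step 5.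

Step 4
Reactants: 7 2-hydroxy-5-methyl-4-oxohexanoic acid
Product: 9 2-[(tert-butyldimethylsilyl)oxy]-5-methyl-4-oxohexanoic acid, via bis-silylated hydroxy acid 8 (not isolated)
Conditions: TBSCl, imidazole, DMF, rt; then AcOH, THF–H2O, rt
Reagents that add atoms: tert-butyldimethylsilyl chloride, CC(C)(C)[Si](C)(C)Cl
Why: Silylation of hydroxyl and carboxyl followed by hydrolysis of the labile silyl ester under mild acid should give the O-silyl acid while avoiding base, which would eliminate the β-silyloxy ketone.

Step 5
Reactants: 5 (5R)-5-menthyloxy-4-allylbutenolide; 9 2-[(tert-butyldimethylsilyl)oxy]-5-methyl-4-oxohexanoic acid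
Product: 11 cis-fused 5-allyl-8-hydroxy-8-isopropyl-4-menthyloxy-6-(tert-butyldimethylsilyloxy)-3-oxabicyclo[3.3.0]octan-2-one (both epimers at the silyloxy carbon), via lactone enolate 10 (not isolated)
Conditions: Ir[dF(CF3)ppy]2(dtbbpy)PF6 (2 mol %), K2HPO4, DMF, blue LEDs, rt
Reagents that add atoms: none
Why: Proposed new method: the excited trivalent iridium photocatalyst should oxidise the carboxylate of 9, loss of CO2 gives a nucleophilic α-silyloxy radical at C2 that adds to the β-carbon (C1) of butenolide 5, and the resulting α-lactone radical is reduced by the divalent iridium species to lactone enolate 10, which adds to the pendant isopropyl ketone (C5–C4) faster than it is protonated in aprotic DMF. The closest known reaction types are the photoredox decarboxylative conjugate addition of α-oxy acids, radical–polar crossover sequences in which the enolate is trapped by an internal electrophile, and samarium diiodide ketyl–olefin addition/aldol cascades; what is new is their use as an intermolecular (3+2) annulation that builds a quaternary carbon. The only ring closed is the cyclopentane C1–C5, by a 5-(enolexo)-exo-trig aldol addition. C1 is set by radical attack anti to the menthyloxy group on the neighbouring acetal carbon (auxiliary control), C5 by the obligatory cis fusion of the new ring to the γ-lactone, and C4 by the isopropyl group taking the convex face while the alkoxide sits on the concave face beside the lactone carbonyl; C2 is not controlled. The step needs chemoselective attack on the electron-poor butenolide alkene instead of the allyl group, which the polarity of the radical secures, and ring closure in preference to β-elimination or protonation, which the five-membered tether and the weak phosphate base favour.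

Step 6
Reactants: 11 bicyclic menthyloxy lactone
Product: 14 cis-fused 5-allyl-8-hydroxy-8-isopropyl-6-(tert-butyldimethylsilyloxy)-3-oxabicyclo[3.3.0]octan-2-one (both epimers at the silyloxy carbon), via sodium aldehyde carboxylate 12 (not isolated), via sodium hydroxy carboxylate 13 (not isolated)
Conditions: NaOH, NaBH4, THF–MeOH–H2O, 0 °C to rt; then 1 M HCl to pH 2
Reagents that add atoms: sodium hydroxide, [Na+].[OH-] (its atoms stay only in 12 and 13)
Why: Saponification of the acylal releases menthol and the C15 aldehyde, NaBH4 reduces the aldehyde and acidification relactonises the cis hydroxy acid (standard reductive removal of an alkoxybutenolide auxiliary), and no stereocenter is touched because the aldehyde sits on quaternary C1.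

Step 7
Reactants: 14 bicyclic γ-lactone
Product: 15 2-allyl-3-[(tert-butyldimethylsilyl)oxy]-5-hydroxy-2-(hydroxymethyl)-5-isopropyl-N-methoxy-N-methylcyclopentane-1-carboxamide
Conditions: MeNHOMe·HCl, AlMe3, CH2Cl2, 0 °C to rt; used directly
Reagents that add atoms: N,O-dimethylhydroxylamine hydrochloride, CNOC.Cl
Why: Aluminium amide aminolysis of the γ-lactone (Weinreb amide formation) should open the temporary ring, freeing the C15 primary alcohol and turning C6 into an acyl donor without touching C5.

Step 8
Reactants: 15 hydroxy Weinreb amide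
Product: 16 O-{[C15] methyl} 1H-imidazole-1-carbothioate of 15 (primary alcohol thioacylated)
Conditions: 1,1'-thiocarbonyldiimidazole, DMAP (cat.), CH2Cl2, 40 °C
Reagents that add atoms: 1,1'-thiocarbonyldiimidazole, S=C(n1ccnc1)n1ccnc1
Why: Thioacylation of the primary alcohol (first half of a Barton–McCombie deoxygenation) should be selective over the hindered tertiary C4 hydroxyl and also blocks relactonisation of the hydroxy amide.

Step 9
Reactants: 16 thiocarbonylimidazolide
Product: 17 2-allyl-3-[(tert-butyldimethylsilyl)oxy]-5-hydroxy-5-isopropyl-N-methoxy-N,2-dimethylcyclopentane-1-carboxamide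
Conditions: Bu3SnH, AIBN, toluene, 110 °C
Reagents that add atoms: none
Why: Barton–McCombie radical deoxygenation converts C15–O into the C1 methyl group without affecting the quaternary center.

Step 10
Reactants: 17 deoxygenated Weinreb amide; 18 2-methylallylmagnesium chloride
Product: 19 1-{2-allyl-3-[(tert-butyldimethylsilyl)oxy]-5-hydroxy-5-isopropyl-2-methylcyclopentyl}-3-methylbut-3-en-1-one
Conditions: THF, −78 to −20 °C; cold aq. NH4Cl
Reagents that add atoms: none
Why: Grignard addition to the Weinreb amide stops at the chelated tetrahedral intermediate and should give the β,γ-unsaturated ketone without epimerising C5, the excess reagent first deprotonating the tertiary alcohol.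

Step 11
Reactants: 19 allyl methallyl ketone
Product: 20 2ξ-[(tert-butyldimethylsilyl)oxy]-4β-hydroxydauc-8-en-6-one
Conditions: second-generation Grubbs catalyst (H2IMes)(PCy3)Cl2Ru=CHPh (5 mol %), CH2Cl2 (high dilution), 40 °C
Reagents that add atoms: none
Why: Ring-closing metathesis between the allyl group on C1 and the methallyl ketone on C5 closes the seven-membered ring with the trisubstituted C8=C9 alkene, and the trans ring fusion follows from the trans arrangement of the two chains fixed in step 5.

Step 12
Reactants: 20 silyl ether ketone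
Product: 21 2ξ,4β-dihydroxydauc-8-en-6-one
Conditions: HF·pyridine, THF, 0 °C to rt
Reagents that add atoms: none
Why: Fluoride-mediated desilylation under weakly acidic conditions frees the C2 hydroxyl without moving the β,γ-double bond into conjugation.

Step 13
Reactants: 21 dihydroxy ketone
Product: 22 4β-hydroxydauc-8-ene-2,6-dione
Conditions: Dess–Martin periodinane, NaHCO3, CH2Cl2, 0 °C to rt
Reagents that add atoms: none
Why: Dess–Martin oxidation of the secondary C2 alcohol (the tertiary C4 alcohol is inert) merges both C2 epimers into one diketol under near-neutral conditions.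

Step 14
Reactants: 22 diketol
Product: 23 dauc-8-ene-2α,4β,6α-triol
Conditions: Me4NBH(OAc)3, MeCN–AcOH, −30 to −20 °C
Reagents that add atoms: none
Why: Evans–Saksena hydroxyl-directed reduction delivers hydride intramolecularly from boron bound to the β-face C4 hydroxyl to both β-ketones, so the C2 and C6 hydroxyls should both form anti to the C4 hydroxyl (2α and 6α).

Step 15
Reactants: 23 triol; 24 angelic acid
Product: 26 4β-hydroxydauc-8-ene-2α,6α-diyl bis[(2Z)-2-methylbut-2-enoate] (target), via angelic 2,4,6-trichlorobenzoic anhydride 25 (not isolated)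
Conditions: 24, 2,4,6-trichlorobenzoyl chloride, Et3N, toluene, rt; then 23, toluene, 75 °C
Reagents that add atoms: 2,4,6-trichlorobenzoyl chloride, O=C(Cl)c1c(Cl)cc(Cl)cc1Cl (its atoms stay only in 25)
Why: Yamaguchi-type acylation through the mixed anhydride should esterify the two hindered secondary alcohols while leaving the tertiary C4 hydroxyl free, and is an established way to introduce angelates with little Z-to-E isomerisation.

**Compound list**

1 | pent-4-enal | C=CCCC=O | starting material
2 | glyoxylic acid monohydrate (2,2-dihydroxyacetic acid) | OC(O)C(=O)O | starting material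
3 | 5-hydroxy-4-(prop-2-en-1-yl)furan-2(5H)-one (racemic) | C=CCC1=CC(=O)OC1O | intermediate
4 | (1R,2S,5R)-(−)-menthol | O[C@@H]1C[C@H](C)CC[C@H]1C(C)C | starting material
5 | (5R)-5-{[(1R,2S,5R)-5-methyl-2-(propan-2-yl)cyclohexyl]oxy}-4-(prop-2-en-1-yl)furan-2(5H)-one | C=CCC1=CC(=O)O[C@H]1O[C@@H]2C[C@H](C)CC[C@H]2C(C)C | intermediate
6 | 3-methylbutan-2-one | CC(C)C(C)=O | starting material
7 | 2-hydroxy-5-methyl-4-oxohexanoic acid (racemic) | CC(C)C(=O)CC(O)C(=O)O | intermediate
8 | tert-butyldimethylsilyl 2-[(tert-butyldimethylsilyl)oxy]-5-methyl-4-oxohexanoate (not isolated) | CC(C)C(=O)CC(O[Si](C)(C)C(C)(C)C)C(=O)O[Si](C)(C)C(C)(C)C | intermediate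
9 | 2-[(tert-butyldimethylsilyl)oxy]-5-methyl-4-oxohexanoic acid (racemic) | CC(C)C(=O)CC(O[Si](C)(C)C(C)(C)C)C(=O)O | intermediate
10 | lactone enolate (anion) formed by radical addition at C4 of 5 anti to the menthyloxy group (not isolated) | C=CC[C@@]1(C(O[Si](C)(C)C(C)(C)C)CC(=O)C(C)C)C=C([O-])O[C@H]1O[C@@H]2C[C@H](C)CC[C@H]2C(C)C | intermediate
11 | cis-fused 5-allyl-8-hydroxy-8-isopropyl-4-menthyloxy-6-(tert-butyldimethylsilyloxy)-3-oxabicyclo[3.3.0]octan-2-one; menthyloxy trans to the cyclopentane, 8-OH on the concave face (cis to the lactone ring), 8-isopropyl on the convex face, both 6-epimers | C=CC[C@@]1([C@H](O[C@@H]3C[C@H](C)CC[C@H]3C(C)C)OC2=O)C(O[Si](C)(C)C(C)(C)C)C[C@@](O)(C(C)C)[C@@H]12 | intermediate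
12 | sodium 2-allyl-2-formyl-5-hydroxy-5-isopropyl-3-(tert-butyldimethylsilyloxy)cyclopentane-1-carboxylate (not isolated) | [Na+].C=CC[C@@]1(C=O)C(O[Si](C)(C)C(C)(C)C)C[C@@](O)(C(C)C)[C@@H]1C(=O)[O-] | intermediate
13 | sodium 2-allyl-5-hydroxy-2-(hydroxymethyl)-5-isopropyl-3-(tert-butyldimethylsilyloxy)cyclopentane-1-carboxylate (not isolated) | [Na+].C=CC[C@@]1(CO)C(O[Si](C)(C)C(C)(C)C)C[C@@](O)(C(C)C)[C@@H]1C(=O)[O-] | intermediate
14 | cis-fused 5-allyl-8-hydroxy-8-isopropyl-6-(tert-butyldimethylsilyloxy)-3-oxabicyclo[3.3.0]octan-2-one; 8-OH concave, 8-isopropyl convex, both 6-epimers | C=CC[C@@]1(COC2=O)C(O[Si](C)(C)C(C)(C)C)C[C@@](O)(C(C)C)[C@@H]12 | intermediate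
15 | 2-allyl-3-[(tert-butyldimethylsilyl)oxy]-5-hydroxy-2-(hydroxymethyl)-5-isopropyl-N-methoxy-N-methylcyclopentane-1-carboxamide (hydroxymethyl cis to the amide, both 3-epimers) | C=CC[C@@]1(CO)C(O[Si](C)(C)C(C)(C)C)C[C@@](O)(C(C)C)[C@@H]1C(=O)N(C)OC | intermediate
16 | O-({1-allyl-5-[(tert-butyldimethylsilyl)oxy]-3-hydroxy-3-isopropyl-2-[methoxy(methyl)carbamoyl]cyclopentyl}methyl) 1H-imidazole-1-carbothioate | C=CC[C@@]1(COC(=S)n2ccnc2)C(O[Si](C)(C)C(C)(C)C)C[C@@](O)(C(C)C)[C@@H]1C(=O)N(C)OC | intermediate
17 | 2-allyl-3-[(tert-butyldimethylsilyl)oxy]-5-hydroxy-5-isopropyl-N-methoxy-N,2-dimethylcyclopentane-1-carboxamide (methyl cis to the amide) | C=CC[C@@]1(C)C(O[Si](C)(C)C(C)(C)C)C[C@@](O)(C(C)C)[C@@H]1C(=O)N(C)OC | intermediate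
18 | 2-methylallylmagnesium chloride | CC(=C)C[Mg]Cl | starting material
19 | 1-{2-allyl-3-[(tert-butyldimethylsilyl)oxy]-5-hydroxy-5-isopropyl-2-methylcyclopentyl}-3-methylbut-3-en-1-one | C=CC[C@@]1(C)C(O[Si](C)(C)C(C)(C)C)C[C@@](O)(C(C)C)[C@@H]1C(=O)CC(C)=C | intermediate
20 | 2ξ-[(tert-butyldimethylsilyl)oxy]-4β-hydroxydauc-8-en-6-one (trans-fused, 5α-H) | O=C1CC(C)=CC[C@@]2(C)C(O[Si](C)(C)C(C)(C)C)C[C@@](O)(C(C)C)[C@H]12 | intermediate
21 | 2ξ,4β-dihydroxydauc-8-en-6-one | O=C1CC(C)=CC[C@@]2(C)C(O)C[C@@](O)(C(C)C)[C@H]12 | intermediate
22 | 4β-hydroxydauc-8-ene-2,6-dione | O=C1CC(C)=CC[C@@]2(C)C(=O)C[C@@](O)(C(C)C)[C@H]12 | intermediate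
23 | dauc-8-ene-2α,4β,6α-triol | O[C@H]1CC(C)=CC[C@@]2(C)[C@@H](O)C[C@@](O)(C(C)C)[C@H]12 | intermediate
24 | angelic acid ((2Z)-2-methylbut-2-enoic acid) | C/C=C(/C)C(=O)O | starting material
25 | (2Z)-2-methylbut-2-enoic 2,4,6-trichlorobenzoic anhydride (not isolated) | C/C=C(/C)C(=O)OC(=O)c1c(Cl)cc(Cl)cc1Cl | intermediate
26 | (1R,2S,4R,5S,6S)-4-hydroxydauc-8-ene-2,6-diyl bis[(2Z)-2-methylbut-2-enoate] | C/C=C(/C)C(=O)O[C@H]1CC(C)=CC[C@@]2(C)[C@@H](OC(=O)/C(C)=C\C)C[C@@](O)(C(C)C)[C@H]12 | target

**Step count and risks**

Total step count: 15. Longest linear sequence: 13 steps (steps 1, 2 and 5–15; equally steps 3, 4 and 5–15).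

Steps most likely to fail:

1. Step 5 (proposed new method). The lactone enolate may be protonated before it cyclises, leaving only the open conjugate adduct. Radical addition to the hindered β,β-disubstituted butenolide may be too slow. The phosphate base may eliminate the β-silyloxy group of 9. The fallback uses known reactions, sets out from 9 (with 5) and comes back at 11. It makes the two bonds in two pots and generates the enolate regiospecifically by reductive cleavage of a carbon–sulfur bond. Acid 9 is esterified with N-hydroxypyridine-2-thione (DCC, CH2Cl2, dark) to the Barton ester F1. Visible-light photolysis of F1 in the presence of 5 should give the α-(pyridin-2-ylsulfanyl) lactone F2 by decarboxylation, radical conjugate addition anti to the menthyloxy group and transfer of the pyridylthio group (Barton decarboxylative addition). Samarium diiodide (THF, −78 °C) then cleaves the C–S bond, and the samarium enolate closes C5–C4 by a Reformatsky-type aldol addition to give 11.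

2. Step 9. Fragmentation of the tin adduct radical to a primary neopentyl radical may be slow, so that reduction of the thiocarbonyl group returns the alcohol. The fallback sets out from 15 and comes back at 17, replacing the radical deoxygenation by an ionic one through the aldehyde. Dess–Martin oxidation of 15 gives the non-enolisable neopentyl aldehyde F3. Condensation with p-toluenesulfonyl hydrazide gives the tosylhydrazone F4. Reduction with catecholborane followed by sodium acetate trihydrate (hydrazone reduction with loss of sulfinate and N2) should give 17.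

3. Step 15. Acylation of the two hindered hydroxyls may be incomplete, and the angeloyl unit may isomerise to the E (tigloyl) geometry. The fallback sets out from 23 and comes back at 26, building the Z-alkene after the ester bond is in place. Triol 23 is acylated with 2-[bis(2,2,2-trifluoroethoxy)phosphoryl]propanoic acid (DCC, DMAP, CH2Cl2) to the bis(phosphonopropionate) F5. A double Still–Gennari olefination with acetaldehyde (KHMDS, 18-crown-6, THF, −78 °C) should then give both (Z)-2-methylbut-2-enoates of 26.

**Further compounds**

F1 | step 5 | 2-thioxopyridin-1(2H)-yl 2-[(tert-butyldimethylsilyl)oxy]-5-methyl-4-oxohexanoate | CC(C)C(=O)CC(O[Si](C)(C)C(C)(C)C)C(=O)ON1C=CC=CC1=S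
F2 | step 5 | (5R)-4-allyl-5-menthyloxy-3-(pyridin-2-ylsulfanyl)-4-{1-[(tert-butyldimethylsilyl)oxy]-4-methyl-3-oxopentyl}dihydrofuran-2(3H)-one | C=CC[C@@]1(C(O[Si](C)(C)C(C)(C)C)CC(=O)C(C)C)C(Sc2ccccn2)C(=O)O[C@H]1O[C@@H]3C[C@H](C)CC[C@H]3C(C)C
F3 | step 9 | 2-allyl-3-[(tert-butyldimethylsilyl)oxy]-2-formyl-5-hydroxy-5-isopropyl-N-methoxy-N-methylcyclopentane-1-carboxamide | C=CC[C@@]1(C=O)C(O[Si](C)(C)C(C)(C)C)C[C@@](O)(C(C)C)[C@@H]1C(=O)N(C)OC
F4 | step 9 | p-toluenesulfonylhydrazone of F3 | C=CC[C@@]1(C=NNS(=O)(=O)c2ccc(C)cc2)C(O[Si](C)(C)C(C)(C)C)C[C@@](O)(C(C)C)[C@@H]1C(=O)N(C)OC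
F5 | step 15 | 4β-hydroxydauc-8-ene-2α,6α-diyl bis{2-[bis(2,2,2-trifluoroethoxy)phosphoryl]propanoate} | CC(C(=O)O[C@H]1CC(C)=CC[C@@]2(C)[C@@H](OC(=O)C(C)P(=O)(OCC(F)(F)F)OCC(F)(F)F)C[C@@](O)(C(C)C)[C@H]12)P(=O)(OCC(F)(F)F)OCC(F)(F)F
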